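**Retrosynthetic overview**

1. Chinikomycin B ⇐ its bis(methoxymethyl)-protected hydroquinone (acetal hydrolysis, then Ag2O). The all-(E) triene ⇐ Stille coupling of an aryl (E)-vinylstannane with the (2E,4E)-5-iodopentadienamide that already carries the five-membered ring. The aryl–vinyl bond ⇐ Stille coupling of the aryl iodide with (E)-1,2-bis(tributylstannyl)ethene.
2. Upper amide ⇐ aniline + (2E,4E,6R)-2,4,6-trimethyldeca-2,4-dienoic acid (C6 from an Evans methylation, both alkenes from Wittig reactions). Arene ⇐ 4-methoxy-2-nitrophenol (Cl ortho to OH, I para to NH2).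
3. Five-membered ring ⇐ N-trifluoroacetyl squaric ester amide + ethylene: rhodium-catalysed C–C activation, loss of one CO and ethylene insertion, a (4+2−1) annulation that is formally 3+2 and makes both CH2–C bonds of the ring at once.
4. Enabling feature: in the cyclopentenone ring the unsubstituted C4H2–C5H2 unit lies between the ketone carbon C1 and the enol carbon C3, and C1(=O)–C2(N)=C3(O) is a squaramide ring with one carbonyl removed. The enol oxygen, kept as OEt, decides which carbonyl leaves.
5. Order of ring formation: benzene ring purchased; cyclopentenone ring in step 2; quinone ring unveiled by oxidation in step 21.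

Key step: step 2

Assumption: the 2-aminocyclopentane-1,3-dione unit is written throughout as the enol tautomer of the target SMILES, and compound 6 as its 1:1 hydrochloride.

**Route**

Step 1
Reactants: 1 diethyl squarate (3,4-diethoxycyclobut-3-ene-1,2-dione); 2 2,2,2-trifluoroacetamide
Product: 3 N-(2-ethoxy-3,4-dioxocyclobut-1-en-1-yl)-2,2,2-trifluoroacetamide
Conditions: NaH (1.1 equiv), THF, 0 °C → rt; then cold 1 M HCl
Reagents that add atoms: none
Why: Addition–elimination (vinylogous acyl substitution) of the sodium amide anion on the squaric diester; the released ethoxide deprotonates the imide-like N–H of the product, and the resulting anion should resist a second substitution.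

Step 2
Reactants: 3 N-(2-ethoxy-3,4-dioxocyclobut-1-en-1-yl)-2,2,2-trifluoroacetamide; 4 ethylene
Product: 5 N-(2-ethoxy-5-oxocyclopent-1-en-1-yl)-2,2,2-trifluoroacetamide
Conditions: [Rh(C2H4)2Cl]2 (5 mol %), P(C6F5)3 (20 mol %), ethylene (10 bar, vented and recharged), 1,4-dioxane, 130 °C
Reagents that add atoms: none
Why: Proposed new method: monovalent rhodium inserts into the strained acyl–acyl bond of the cyclobutenedione to give a rhodacyclopentenedione, CO is extruded from the acyl group next to the ethoxy-bearing carbon to give a rhodacyclobutenone (a rhodium-bound alkoxy-vinylketene), ethylene inserts to a rhodacyclohexenone, and C–C reductive elimination releases the cyclopentenone, so that the two CH2 carbons of ethylene become bonded to the ring carbonyl carbon and to the enol-ether carbon. The closest known reaction type is the ruthenium- or rhodium-catalysed decarbonylative reconstruction of cyclobutenediones with norbornene to cyclopentenones, together with the rhodium-catalysed cut-and-sew carboacylation of olefins with cyclobutenones; ethylene as the olefin and an amido alkoxy squarate as the substrate are new. The five-membered ring is closed as a formal 3+2 (4+2−1) annulation by reductive elimination from the six-membered rhodacycle, and no stereocentre is formed. The step needs loss of the CO next to C–OEt and not of the CO next to C–N; this should be secured because the ethoxy oxygen is the only strong π-donor and stabilises the carbene-like Rh–C(OEt) terminus, whereas the nitrogen lone pair is tied up by the trifluoroacetyl group and no base is present to ionise the N–H. It also needs CO loss before olefin insertion (otherwise a 4+2 product would form) and reductive elimination before β-hydride elimination, which the CO-free, repeatedly vented ethylene atmosphere, the electron-poor phosphine and the rigid metallacycle should favour. Release of the ring strain of the four-membered dione drives the sequence.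

Step 3
Reactants: 5 N-(2-ethoxy-5-oxocyclopent-1-en-1-yl)-2,2,2-trifluoroacetamide
Product: 6 2-amino-3-hydroxycyclopent-2-en-1-one hydrochloride
Conditions: 3 M HCl (aq.), 1,4-dioxane, 70 °C; evaporate
Reagents that add atoms: water, O; hydrogen chloride, Cl
Why: Acid hydrolysis of the vinylogous ester (enol ether) and of the trifluoroacetamide; the product is held as the ammonium salt of a vinylogous acid, which cannot self-condense.

Step 4
Reactants: 7 ethyl (E)-4-oxobut-2-enoate
Product: 8 ethyl (2E,4E)-5-iodopenta-2,4-dienoate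
Conditions: CrCl2 (6 equiv), CHI3 (2 equiv), THF, 0 °C, dark
Reagents that add atoms: iodoform, IC(I)I
Why: Takai olefination: the gem-dichromium species from CHI3 adds to the aldehyde only and should give the (E)-vinyl iodide, while the existing 2E alkene and the ester are carried through unchanged.

Step 5
Reactants: 8 ethyl (2E,4E)-5-iodopenta-2,4-dienoate
Product: 9 (2E,4E)-5-iodopenta-2,4-dienoic acid
Conditions: LiOH, THF/H2O, 0 °C → rt; then 1 M HCl
Reagents that add atoms: lithium hydroxide, [Li+].[OH-]
Why: Saponification of the ethyl ester at low temperature, where hydroxide attack at the iodine-bearing diene terminus should not compete.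

Step 6
Reactants: 9 (2E,4E)-5-iodopenta-2,4-dienoic acid; 6 2-amino-3-hydroxycyclopent-2-en-1-one hydrochloride
Product: 11 (2E,4E)-N-(2-hydroxy-5-oxocyclopent-1-en-1-yl)-5-iodopenta-2,4-dienamide, via (2E,4E)-5-iodopenta-2,4-dienoyl chloride 10 (not isolated)
Conditions: (COCl)2, DMF (cat.), CH2Cl2, 0 °C → rt, concentrate; then 6, Et3N (3.2 equiv), THF/DMF, −20 °C → rt
Reagents that add atoms: oxalyl chloride, O=C(Cl)C(Cl)=O (chlorine of intermediate 10 only)
Why: Acyl chloride formation followed by N-acylation of the liberated 2-amino enol (amide formation); an O-acyl by-product should pass its acyl group to nitrogen or be cleaved on work-up.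

Step 7
Reactants: 12 (R)-4-benzyloxazolidin-2-one; 13 hexanoyl chloride
Product: 14 (R)-4-benzyl-3-hexanoyloxazolidin-2-one
Conditions: n-BuLi, THF, −78 °C; then 13, −78 °C → 0 °C
Reagents that add atoms: none
Why: N-acylation of the lithiated oxazolidinone with the acid chloride, which prepares the imide for the Evans alkylation.

Step 8
Reactants: 14 (R)-4-benzyl-3-hexanoyloxazolidin-2-one
Product: 15 (R)-4-benzyl-3-[(R)-2-methylhexanoyl]oxazolidin-2-one
Conditions: NaN(SiMe3)2, THF, −78 °C; then MeI, −78 °C
Reagents that add atoms: iodomethane, CI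
Why: Evans asymmetric alkylation: the chelated (Z)-sodium enolate is methylated on the face opposite the benzyl group, which with the (R)-auxiliary sets the (R)-configured α-carbon (the later C6 of the side chain).

Step 9
Reactants: 15 (R)-4-benzyl-3-[(R)-2-methylhexanoyl]oxazolidin-2-one
Product: 16 (R)-2-methylhexan-1-ol
Conditions: LiBH4, H2O (1 equiv), Et2O, 0 °C
Reagents that add atoms: none
Why: Reductive cleavage of the imide by LiBH4 gives the primary alcohol without touching the α-stereocentre and releases the auxiliary.

Step 10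
Reactants: 16 (R)-2-methylhexan-1-ol; 17 2-(triphenylphosphoranylidene)propanal
Product: 19 (2E,4R)-2,4-dimethyloct-2-enal, via (R)-2-methylhexanal 18 (not isolated)
Conditions: TEMPO (10 mol %), PhI(OAc)2, CH2Cl2, rt; wash aq. NaHCO3; then 17, toluene, 80 °C
Reagents that add atoms: none
Why: Oxoammonium (TEMPO) oxidation to the aldehyde without epimerisation, then Wittig olefination with the stabilised formyl ylide, which should give the (E)-trisubstituted enal; the volatile, epimerisable aldehyde is used as its solution.

Step 11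
Reactants: 19 (2E,4R)-2,4-dimethyloct-2-enal; 20 ethyl 2-(triphenylphosphoranylidene)propanoate
Product: 21 ethyl (2E,4E,6R)-2,4,6-trimethyldeca-2,4-dienoate
Conditions: toluene, 100 °C
Reagents that add atoms: none
Why: Wittig olefination with the stabilised ester ylide should give the (E)-2-methyl enoate and so the (2E,4E)-diene.

Step 12
Reactants: 21 ethyl (2E,4E,6R)-2,4,6-trimethyldeca-2,4-dienoate
Product: 22 (2E,4E,6R)-2,4,6-trimethyldeca-2,4-dienoic acid
Conditions: LiOH, THF/MeOH/H2O, 50 °C; then 1 M HCl
Reagents that add atoms: lithium hydroxide, [Li+].[OH-]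
Why: Saponification of the hindered α-methyl dienoate; the remote stereocentre is not acidic and the conjugated geometry is the stable one.

Step 13
Reactants: 23 4-methoxy-2-nitrophenol
Product: 24 2-chloro-4-methoxy-6-nitrophenol
Conditions: N-chlorosuccinimide, MeCN, 60 °C
Reagents that add atoms: N-chlorosuccinimide, O=C1CCC(=O)N1Cl
Why: Electrophilic aromatic chlorination: the free hydroxyl directs to its only open ortho position (para is blocked by OMe), which is also meta to the nitro group.

Step 14
Reactants: 24 2-chloro-4-methoxy-6-nitrophenol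
Product: 25 2-chloro-6-nitrobenzene-1,4-diol
Conditions: BBr3, CH2Cl2, −78 °C → rt; then H2O
Reagents that add atoms: none
Why: Lewis acid cleavage of the aryl methyl ether (BBr3 demethylation); the nitro and chloro groups are inert.

Step 15
Reactants: 25 2-chloro-6-nitrobenzene-1,4-diol
Product: 26 1-chloro-2,5-bis(methoxymethoxy)-3-nitrobenzene
Conditions: MOMCl, i-Pr2NEt, CH2Cl2, 0 °C → rt
Reagents that add atoms: chloromethyl methyl ether, COCCl
Why: O-alkylation of both phenols with chloromethyl methyl ether (acetal protection of the hydroquinone), chosen because the small acetals should not block the later coupling at the flanked carbon.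

Step 16
Reactants: 26 1-chloro-2,5-bis(methoxymethoxy)-3-nitrobenzene
Product: 27 3-chloro-2,5-bis(methoxymethoxy)aniline
Conditions: H2 (1 atm), Pt/C (sulfided), EtOAc, rt
Reagents that add atoms: none
Why: Chemoselective catalytic hydrogenation of the nitro group over sulfided platinum, which spares the aryl chloride and the acetals.

Step 17
Reactants: 27 3-chloro-2,5-bis(methoxymethoxy)aniline
Product: 28 3-chloro-4-iodo-2,5-bis(methoxymethoxy)aniline
Conditions: N-iodosuccinimide, MeCN, 0 °C, dark
Reagents that add atoms: N-iodosuccinimide, O=C1CCC(=O)N1I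
Why: Electrophilic aromatic iodination para to the amino group, the strongest donor, at a position that is also ortho to an alkoxy group.

Step 18
Reactants: 22 (2E,4E,6R)-2,4,6-trimethyldeca-2,4-dienoic acid; 28 3-chloro-4-iodo-2,5-bis(methoxymethoxy)aniline
Product: 30 (2E,4E,6R)-N-[3-chloro-4-iodo-2,5-bis(methoxymethoxy)phenyl]-2,4,6-trimethyldeca-2,4-dienamide, via (2E,4E,6R)-2,4,6-trimethyldeca-2,4-dienoyl chloride 29 (not isolated)
Conditions: (COCl)2, DMF (cat.), CH2Cl2, 0 °C → rt, concentrate; then 28, pyridine, CH2Cl2, 0 °C → rt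
Reagents that add atoms: oxalyl chloride, O=C(Cl)C(Cl)=O (chlorine of intermediate 29 only)
Why: Acyl chloride formation and N-acylation of the aniline (amide formation); the dienoyl chloride has no α-hydrogen, so the alkene geometry and the remote stereocentre should be safe.

Step 19
Reactants: 30 (2E,4E,6R)-N-[3-chloro-4-iodo-2,5-bis(methoxymethoxy)phenyl]-2,4,6-trimethyldeca-2,4-dienamide; 31 (E)-1,2-bis(tributylstannyl)ethene
Product: 32 (2E,4E,6R)-N-{3-chloro-2,5-bis(methoxymethoxy)-4-[(E)-2-(tributylstannyl)ethenyl]phenyl}-2,4,6-trimethyldeca-2,4-dienamide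
Conditions: Pd2(dba)3 (5 mol %), P(2-furyl)3 (20 mol %), CuI (20 mol %), 31 (3 equiv), NMP, 70 °C
Reagents that add atoms: none
Why: Stille coupling of the aryl iodide with an excess of the distannane, so that only one tin is exchanged; the coupling proceeds with retention and should leave the (E)-vinylstannane, and the aryl chloride does not add to zerovalent palladium under these conditions.

Step 20
Reactants: 32 (2E,4E,6R)-N-{3-chloro-2,5-bis(methoxymethoxy)-4-[(E)-2-(tributylstannyl)ethenyl]phenyl}-2,4,6-trimethyldeca-2,4-dienamide; 11 (2E,4E)-N-(2-hydroxy-5-oxocyclopent-1-en-1-yl)-5-iodopenta-2,4-dienamide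
Product: 33 (2E,4E,6R)-N-{3-chloro-4-[(1E,3E,5E)-7-[(2-hydroxy-5-oxocyclopent-1-en-1-yl)amino]-7-oxohepta-1,3,5-trien-1-yl]-2,5-bis(methoxymethoxy)phenyl}-2,4,6-trimethyldeca-2,4-dienamide
Conditions: PdCl2(MeCN)2 (10 mol %), DMF, rt, dark
Reagents that add atoms: none
Why: Stille coupling of vinylstannane and vinyl iodide with retention of both alkene geometries, which completes the all-(E) triene under neutral conditions that should tolerate the free vinylogous acid.

Step 21
Reactants: 33 (2E,4E,6R)-N-{3-chloro-4-[(1E,3E,5E)-7-[(2-hydroxy-5-oxocyclopent-1-en-1-yl)amino]-7-oxohepta-1,3,5-trien-1-yl]-2,5-bis(methoxymethoxy)phenyl}-2,4,6-trimethyldeca-2,4-dienamide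
Product: 35 chinikomycin B, via chinikomycin A 34 (not isolated)
Conditions: 3 M HCl (aq.)/THF, 40 °C, dark; extract; then Ag2O, THF, rt
Reagents that add atoms: none
Why: Acid hydrolysis of both aryl methoxymethyl acetals, then oxidation of the hydroquinone to the p-quinone by Ag2O, a mild oxidant that should not touch the polyene amides or the vinylogous acid.

**Compound list**

1 | diethyl squarate (3,4-diethoxycyclobut-3-ene-1,2-dione) | CCOC1=C(OCC)C(=O)C1=O | starting material
2 | 2,2,2-trifluoroacetamide | NC(=O)C(F)(F)F | starting material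
3 | N-(2-ethoxy-3,4-dioxocyclobut-1-en-1-yl)-2,2,2-trifluoroacetamide | CCOC1=C(NC(=O)C(F)(F)F)C(=O)C1=O | intermediate
4 | ethylene | C=C | starting material
5 | N-(2-ethoxy-5-oxocyclopent-1-en-1-yl)-2,2,2-trifluoroacetamide | CCOC1=C(NC(=O)C(F)(F)F)C(=O)CC1 | intermediate
6 | 2-amino-3-hydroxycyclopent-2-en-1-one hydrochloride | Cl.NC1=C(O)CCC1=O | intermediate
7 | ethyl (E)-4-oxobut-2-enoate | CCOC(=O)/C=C/C=O | starting material
8 | ethyl (2E,4E)-5-iodopenta-2,4-dienoate | CCOC(=O)/C=C/C=C/I | intermediate
9 | (2E,4E)-5-iodopenta-2,4-dienoic acid | OC(=O)/C=C/C=C/I | intermediate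
10 | (2E,4E)-5-iodopenta-2,4-dienoyl chloride | ClC(=O)/C=C/C=C/I | intermediate
11 | (2E,4E)-N-(2-hydroxy-5-oxocyclopent-1-en-1-yl)-5-iodopenta-2,4-dienamide | O=C(/C=C/C=C/I)NC1=C(O)CCC1=O | intermediate
12 | (R)-4-benzyloxazolidin-2-one | O=C1N[C@H](Cc2ccccc2)CO1 | starting material
13 | hexanoyl chloride | CCCCCC(=O)Cl | starting material
14 | (R)-4-benzyl-3-hexanoyloxazolidin-2-one | CCCCCC(=O)N1[C@H](Cc2ccccc2)COC1=O | intermediate
15 | (R)-4-benzyl-3-[(R)-2-methylhexanoyl]oxazolidin-2-one | CCCC[C@@H](C)C(=O)N1[C@H](Cc2ccccc2)COC1=O | intermediate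
16 | (R)-2-methylhexan-1-ol | CCCC[C@@H](C)CO | intermediate
17 | 2-(triphenylphosphoranylidene)propanal | CC(C=O)=P(c1ccccc1)(c1ccccc1)c1ccccc1 | starting material
18 | (R)-2-methylhexanal | CCCC[C@@H](C)C=O | intermediate
19 | (2E,4R)-2,4-dimethyloct-2-enal | CCCC[C@@H](C)/C=C(\C)C=O | intermediate
20 | ethyl 2-(triphenylphosphoranylidene)propanoate | CCOC(=O)C(C)=P(c1ccccc1)(c1ccccc1)c1ccccc1 | starting material
21 | ethyl (2E,4E,6R)-2,4,6-trimethyldeca-2,4-dienoate | CCCC[C@@H](C)/C=C(C)/C=C(\C)C(=O)OCC | intermediate
22 | (2E,4E,6R)-2,4,6-trimethyldeca-2,4-dienoic acid | CCCC[C@@H](C)/C=C(C)/C=C(\C)C(=O)O | intermediate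
23 | 4-methoxy-2-nitrophenol | COc1ccc(O)c([N+](=O)[O-])c1 | starting material
24 | 2-chloro-4-methoxy-6-nitrophenol | COc1cc(Cl)c(O)c([N+](=O)[O-])c1 | intermediate
25 | 2-chloro-6-nitrobenzene-1,4-diol | Oc1cc(Cl)c(O)c([N+](=O)[O-])c1 | intermediate
26 | 1-chloro-2,5-bis(methoxymethoxy)-3-nitrobenzene | COCOc1cc(Cl)c(OCOC)c([N+](=O)[O-])c1 | intermediate
27 | 3-chloro-2,5-bis(methoxymethoxy)aniline | COCOc1cc(N)c(OCOC)c(Cl)c1 | intermediate
28 | 3-chloro-4-iodo-2,5-bis(methoxymethoxy)aniline | COCOc1cc(N)c(OCOC)c(Cl)c1I | intermediate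
29 | (2E,4E,6R)-2,4,6-trimethyldeca-2,4-dienoyl chloride | CCCC[C@@H](C)/C=C(C)/C=C(\C)C(=O)Cl | intermediate
30 | (2E,4E,6R)-N-[3-chloro-4-iodo-2,5-bis(methoxymethoxy)phenyl]-2,4,6-trimethyldeca-2,4-dienamide | CCCC[C@@H](C)/C=C(C)/C=C(\C)C(=O)Nc1cc(OCOC)c(I)c(Cl)c1OCOC | intermediate
31 | (E)-1,2-bis(tributylstannyl)ethene | CCCC[Sn](CCCC)(CCCC)/C=C/[Sn](CCCC)(CCCC)CCCC | starting material
32 | (2E,4E,6R)-N-{3-chloro-2,5-bis(methoxymethoxy)-4-[(E)-2-(tributylstannyl)ethenyl]phenyl}-2,4,6-trimethyldeca-2,4-dienamide | CCCC[C@@H](C)/C=C(C)/C=C(\C)C(=O)Nc1cc(OCOC)c(/C=C/[Sn](CCCC)(CCCC)CCCC)c(Cl)c1OCOC | intermediate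
33 | (2E,4E,6R)-N-{3-chloro-4-[(1E,3E,5E)-7-[(2-hydroxy-5-oxocyclopent-1-en-1-yl)amino]-7-oxohepta-1,3,5-trien-1-yl]-2,5-bis(methoxymethoxy)phenyl}-2,4,6-trimethyldeca-2,4-dienamide | CCCC[C@@H](C)/C=C(C)/C=C(\C)C(=O)Nc1cc(OCOC)c(/C=C/C=C/C=C/C(=O)NC2=C(O)CCC2=O)c(Cl)c1OCOC | intermediate
34 | chinikomycin A (the hydroquinone of the target) | CCCC[C@@H](C)/C=C(C)/C=C(\C)C(=O)Nc1cc(O)c(/C=C/C=C/C=C/C(=O)NC2=C(O)CCC2=O)c(Cl)c1O | intermediate
35 | chinikomycin B | CCCC[C@@H](C)/C=C(C)/C=C(\C)C(=O)NC1=CC(=O)C(/C=C/C=C/C=C/C(=O)NC2=C(O)CCC2=O)=C(Cl)C1=O | target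

**Step count and risks**

Total step count: 21.
Longest linear sequence: 10 steps (steps 7, 8, 9, 10, 11, 12, 18, 19, 20, 21, from (R)-4-benzyloxazolidin-2-one).

Steps most likely to fail:

Step 2 (Proposed new method). Oxidative addition into the donor-substituted dione may be too slow. CO may be lost from the acyl group next to nitrogen, which would give the regioisomeric enone. Ethylene may insert before CO is lost. β-Hydride elimination may open the metallacycle after insertion.
The fallback uses known chemistry and sets out from trifluoroacetamide 2. Commercial cyclopentane-1,3-dione is converted by diazo transfer (4-acetamidobenzenesulfonyl azide, Et3N, MeCN) into 2-diazocyclopentane-1,3-dione F1. N–H insertion of its carbenoid into 2, catalysed by dirhodium tetraacetate (Rh2(OAc)4, 1,2-dichloroethane, 80 °C), should give N-(2-hydroxy-5-oxocyclopent-1-en-1-yl)-2,2,2-trifluoroacetamide F2. Hydrolysis of F2 under the conditions of step 3 returns to the route at compound 6.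

Step 19. Transmetalation at the doubly ortho-substituted aryl–palladium centre may be slow, and the product stannane may couple a second time or lose its tin by protonolysis.
The fallback sets out from aryl iodide 30 and avoids tin at this stage. A Heck–Mizoroki reaction with commercial pinacol vinylboronate (Pd(OAc)2, P(o-tol)3, n-Bu3N, toluene, 90 °C) should give (2E,4E,6R)-N-{3-chloro-2,5-bis(methoxymethoxy)-4-[(E)-2-(4,4,5,5-tetramethyl-1,3,2-dioxaborolan-2-yl)ethenyl]phenyl}-2,4,6-trimethyldeca-2,4-dienamide F3. Suzuki–Miyaura coupling of F3 with iodide 11 (Pd(PPh3)4, K3PO4, THF/H2O, rt) returns to the route at compound 33 and bypasses compound 32.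

Step 1. The released ethoxide may cleave the trifluoroacetyl group from nitrogen, or the amide anion may be too weak a nucleophile and the ester may be substituted twice or not at all.
The fallback sets out from diethyl squarate 1. One equivalent of ammonia in ethanol at rt should give 3-amino-4-ethoxycyclobut-3-ene-1,2-dione F4; the reaction stops at mono-substitution because the amino group deactivates the second ester. N-Acylation of F4 with trifluoroacetic anhydride and pyridine (CH2Cl2, 0 °C) returns to the route at compound 3.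

**Further compounds**

F1 | step 2 | 2-diazocyclopentane-1,3-dione | [N-]=[N+]=C1C(=O)CCC1=O
F2 | step 2 | N-(2-hydroxy-5-oxocyclopent-1-en-1-yl)-2,2,2-trifluoroacetamide | O=C(NC1=C(O)CCC1=O)C(F)(F)F
F3 | step 19 | (2E,4E,6R)-N-{3-chloro-2,5-bis(methoxymethoxy)-4-[(E)-2-(4,4,5,5-tetramethyl-1,3,2-dioxaborolan-2-yl)ethenyl]phenyl}-2,4,6-trimethyldeca-2,4-dienamide | CCCC[C@@H](C)/C=C(C)/C=C(\C)C(=O)Nc1cc(OCOC)c(/C=C/B2OC(C)(C)C(C)(C)O2)c(Cl)c1OCOC
F4 | step 1 | 3-amino-4-ethoxycyclobut-3-ene-1,2-dione | CCOC1=C(N)C(=O)C1=O
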